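Over the 4.0 h of this run, watch the first hour for the substrate's fall and the later hours for the free catalyst's decline.

    substrate + free catalyst ⇌ target + free catalyst, rate k1*[substrate]*[free catalyst] forward; the back reaction follows from the equilibrium constant (K1 = 0.82, k1 = 0.0081 /M/s)
    target + free catalyst ⇌ isomer of the product + free catalyst, rate k2*[free catalyst]*[target] forward; the back reaction follows from the equilibrium constant (K2 = 2.1, k2 = 0.0078 /M/s)
    isomer of the product + free catalyst ⇌ substrate + free catalyst, rate k3*[free catalyst]*[isomer of the product] forward; the back reaction follows from the equilibrium constant (k3 = 0.0092 /M/s)
    substrate + free catalyst → spent catalyst (k4 = 4.2 × 10⁻⁵ /M/s)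

substrate 3.0 M; free catalyst 39 mM; time 4.0 h

- at 4.0 h, what has stopped the reaction, if anything has (no working catalyst is left / all of the substrate has reacted / forward and back rates have come level / it is still moving)
- share of the substrate used up at 4.0 h
- target at 4.0 h, in percent of the substrate charged
- isomer of the product at 4.0 h, in percent of the substrate charged

- the reaction counts as stopped when no species that holds the substrate changes by six tenths of a point or more over the second half of the time
- run time (flask): 4.0 h

We freeze what hardly moves. The three steps close a cycle, so the substrate's level is

level = 1/(1 + K1 + K1·K2) = 28.2%

At the start, the substrate leaves by step 1 and by the back direction of step 3, at 0.0560 /min of the charge. The isomer of the product rises twice as fast as the target, and it also ends higher, so we draw no crossing. Dividing the start slope by the distance to the level gives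

relaxation constant = (k1 + k3·K1·K2)/(1 − level) = 0.0334 /M/s

The same division gives 0.0350 /M/s for the target and 0.0326 /M/s for the isomer, so we draw one pseudo-first-order curve, scaled three ways. With the catalyst as charged, its time constant is 12.8 min, and we draw the knee of the curve near that time.

With the substrate frozen at its level, the catalyst dies at 0.128 /h. Because that lifetime is far longer than the time constant, the curve reaches its level first, and we reckon that 59.9% of the catalyst stays free at the asked time. The relaxation constant times the free catalyst summed over time gives

relaxations = 14.7

Spent catalyst holds 0.521% of the substrate, so we commit to conversion 71.9%, target 23.0% and isomer 48.4%.

The forecast says forward and back rates have come level, with conversion 71.9%, target 23% and isomer 48.3%. It counts “about 10 relaxation times, so equilibrium is reached”, where we count 14.7.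

The run gives forward and back rates have come level, with conversion 72.0%, target 23.0% and isomer 48.4%. In this flask at 0.400 h, the relaxation constant with the catalyst as charged gives substrate 39.3%, and the reading is 40.5%. For the neighbour flask with 0.0097 M of free catalyst, the same reckoning counts 3.65 relaxations and gives substrate 30.1%. That flask reads 32.2% substrate, with 42.1% of its catalyst free against our frozen 59.9%, and target 22.1%. Lower still, target at the asked time has moved by 5 points at 5.28 mM of free catalyst.

(The constants used here were set for the occasion; no experiment stands behind them.)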